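**Retrosynthetic overview**
Ring labels: A = biaryl ring with its oxygen para to the aryl–aryl bond; B = ring with OH and OAr on neighbouring carbons; C = the 1,4-phenylene; D = biaryl ring with its oxygen ortho to the aryl–aryl bond.
Strategic feature: in ring D the hydroxyl oxygen sits on the carbon directly beside the carbon that carries the A–D bond, so this oxygen can hold ring A as an arenesulfonate (D–O–SO2–A, sulfur on the future biaryl carbon of ring A, which is flanked by the CH2CH2 bridge) and pass it to the neighbouring, brominated carbon.
Last disconnection: the A–D biaryl bond, formed by radical ipso substitution with loss of SO2, which contracts a 19-membered macrocyclic sulfonate to the 16-membered ring.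
The sulfonate ring is opened at S–O (sulfur–fluoride exchange of ArSO2F with an aryl silyl ether), then at the B–O–C diaryl ether (Chan–Lam), giving A–B and C–D bibenzyls, each from Wittig olefination and reduction.
Ring order: four purchased arenes; 19-membered ring closed at S–O; 16-membered ring by contraction; no stereocentre arises.

Key step: step 13

Remark: the target has no stereocentre and its biaryl axis is unspecified, so it is treated as configurationally unconstrained and no stereocontrol is planned; both stilbene geometries are removed by reduction.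

**Route**

Step 1
Reactants: 1 4-methoxy-2-methylbenzenesulfonyl chloride
Product: 2 4-methoxy-2-methylbenzenesulfonyl fluoride
Conditions: KHF2 (sat. aq.), MeCN, rt
Reagents that add atoms: potassium hydrogen difluoride, F.[F-].[K+]
Why: Chloride-to-fluoride exchange at the sulfonyl group with bifluoride should be clean and gives a sulfonyl fluoride that, unlike the chloride, resists hydrolysis, reduction, phosphines and the Wittig chemistry ahead.

Step 2
Reactants: 2 4-methoxy-2-methylbenzenesulfonyl fluoride
Product: 3 2-(bromomethyl)-4-methoxybenzenesulfonyl fluoride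
Conditions: NBS (1.05 equiv), AIBN (cat.), PhCF3, 85 °C
Reagents that add atoms: N-bromosuccinimide, O=C1CCC(=O)N1Br
Why: Wohl–Ziegler radical bromination should take the benzylic CH3 because the SO2F group deactivates the ring towards electrophilic bromination and the S–F bond is inert to bromine radicals; one equivalent of NBS limits dibromination.

Step 3
Reactants: 3 2-(bromomethyl)-4-methoxybenzenesulfonyl fluoride
Product: 4 [2-(fluorosulfonyl)-5-methoxybenzyl]triphenylphosphonium bromide
Conditions: PPh3, PhMe, 80 °C
Reagents that add atoms: triphenylphosphine, c1ccc(cc1)P(c1ccccc1)c1ccccc1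
Why: SN2 quaternisation of PPh3 by the benzylic bromide; PPh3 should not reduce a sulfonyl fluoride as it would a sulfonyl chloride.

Step 4
Reactants: 4 [2-(fluorosulfonyl)-5-methoxybenzyl]triphenylphosphonium bromide; 5 3-benzyloxy-4-methoxybenzaldehyde
Product: 7 4-methoxy-2-[2-(3-benzyloxy-4-methoxyphenyl)ethenyl]benzenesulfonyl fluoride (E/Z mixture), via phosphorus ylide 6 (not isolated)
Conditions: K2CO3, 18-crown-6 (cat.), CH2Cl2, reflux
Reagents that add atoms: none
Why: Wittig olefination under solid–liquid carbonate conditions forms the semistabilised ylide only in low concentration beside the aldehyde, and neither carbonate nor ylide should attack the S–F bond; alkene geometry is irrelevant because the double bond is reduced next.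

Step 5
Reactants: 7 A–B stilbene (E/Z mixture)
Product: 8 2-[2-(3-hydroxy-4-methoxyphenyl)ethyl]-4-methoxybenzenesulfonyl fluoride
Conditions: H2 (1 atm), Pd/C (10%), EtOAc/THF, rt; kept free of base
Reagents that add atoms: none
Why: Heterogeneous catalytic hydrogenation saturates the stilbene and hydrogenolyses the benzyl ether in one operation, while the sulfonyl fluoride is inert to H2 over palladium and, without base, to the liberated phenol.

Step 6
Reactants: 9 2-bromo-3-hydroxybenzaldehyde
Product: 10 2-bromo-3-(tert-butyldimethylsilyloxy)benzaldehyde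
Conditions: TBSCl, imidazole, DMF, rt
Reagents that add atoms: tert-butyldimethylsilyl chloride, CC(C)(C)[Si](C)(C)Cl
Why: Standard imidazole-promoted silylation of a phenol; the silyl ether later serves as the latent nucleophile for sulfur–fluoride exchange.

Step 7
Reactants: 11 4-(bromomethyl)phenylboronic acid pinacol ester
Product: 12 [4-(4,4,5,5-tetramethyl-1,3,2-dioxaborolan-2-yl)benzyl]triphenylphosphonium bromide
Conditions: PPh3, PhMe, 90 °C
Reagents that add atoms: triphenylphosphine, c1ccc(cc1)P(c1ccccc1)c1ccccc1
Why: SN2 quaternisation of PPh3 by the benzylic bromide, with the pinacol boronate as a spectator.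

Step 8
Reactants: 10 2-bromo-3-(tert-butyldimethylsilyloxy)benzaldehyde; 12 ring C phosphonium bromide
Product: 14 tert-butyl[2-bromo-3-[2-[4-(4,4,5,5-tetramethyl-1,3,2-dioxaborolan-2-yl)phenyl]ethenyl]phenoxy]dimethylsilane (E/Z mixture), via boryl-substituted phosphorus ylide 13 (not isolated)
Conditions: NaHMDS (1.05 equiv), THF, −78 °C; then 10, −78 °C to rt
Reagents that add atoms: none
Why: Wittig olefination with the ylide preformed at low temperature by a non-nucleophilic amide base, which should leave the aryl bromide, the aryl silyl ether and the pinacol boronate intact; geometry is irrelevant.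

Step 9
Reactants: 14 C–D stilbene (E/Z mixture)
Product: 15 tert-butyl[2-bromo-3-[2-[4-(4,4,5,5-tetramethyl-1,3,2-dioxaborolan-2-yl)phenyl]ethyl]phenoxy]dimethylsilane
Conditions: TsNHNH2 (excess), NaOAc, THF/H2O, reflux
Reagents that add atoms: none
Why: Diimide, released by base-induced fragmentation of the sulfonyl hydrazide, transfers H2 to the C=C bond in a concerted syn fashion and, unlike H2 over palladium, cannot hydrogenolyse the C–Br bond; the weakly basic acetate buffer should spare the aryl silyl ether.

Step 10
Reactants: 15 C–D bibenzyl pinacol boronate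
Product: 16 [4-[2-[2-bromo-3-(tert-butyldimethylsilyloxy)phenyl]ethyl]phenyl]boronic acid
Conditions: NaIO4, NH4OAc, acetone/H2O, rt
Reagents that add atoms: water, O
Why: Periodate cleaves the pinacol released in the hydrolysis equilibrium (glycol cleavage), pulling the ester over to the free boronic acid needed for copper-mediated coupling, under conditions neutral towards the silyl ether and the bromide.

Step 11
Reactants: 8 A–B bibenzyl phenol sulfonyl fluoride; 16 C–D bibenzyl boronic acid
Product: 17 2-[2-[3-[4-[2-[2-bromo-3-(tert-butyldimethylsilyloxy)phenyl]ethyl]phenoxy]-4-methoxyphenyl]ethyl]-4-methoxybenzenesulfonyl fluoride (open-chain tetraarene)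
Conditions: Cu(OAc)2 (1.5 equiv), pyridine, 4 Å MS, CH2Cl2, air, rt
Reagents that add atoms: none
Why: Chan–Lam oxidative coupling of a phenol with an arylboronic acid by divalent copper at room temperature; pyridine is too weak a base to trigger sulfur–fluoride exchange of the sulfonyl fluoride with either the phenol or the silyl ether, and the aryl bromide is untouched.

Step 12
Reactants: 17 open-chain tetraarene
Product: 18 19-membered macrocyclic aryl arenesulfonate (ring D oxygen bonded to the SO2 group on ring A; bromine on the ring D carbon between the C–O carbon and the bridge-bearing carbon; methoxy groups on rings A and B)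
Conditions: DBU (0.2 equiv), MeCN (0.002 M), 50 °C
Reagents that add atoms: none
Why: Sulfur–fluoride exchange (SuFEx) between an arenesulfonyl fluoride and an aryl silyl ether under amidine catalysis, driven by Si–F bond formation; high dilution should favour closure of the unstrained 19-membered ring over oligomerisation.

Step 13
Reactants: 18 19-membered macrocyclic sulfonate
Product: 19 dimethyl ether of the target (methoxy on rings A and B; free hydroxyl on ring D)
Conditions: Bu3SnH (1.5 equiv) and AIBN (0.3 equiv) by syringe pump over 10 h, PhMe (0.003 M), 90 °C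
Reagents that add atoms: none
Why: Proposed new method: the tributyltin radical abstracts bromine to give a sigma aryl radical on ring D, which adds to the sulfur-bearing ipso carbon of ring A through a five-membered spiro transition state (radical carbon, C–O carbon, O, S, ipso carbon); the spiro cyclohexadienyl radical (spin delocalised onto the ring A carbons bearing OMe and the bridge) rearomatises by C–S cleavage, the aryloxysulfonyl radical loses SO2 and the phenoxyl radical takes hydrogen from Bu3SnH to continue the chain. The closest known reaction type is the hydride-mediated radical 1,5-ipso substitution (radical Truce–Smiles rearrangement) of open-chain arenesulfonates of 2-halophenols to 2-hydroxybiaryls, and radical transannular ring contraction of macrocyclic bis(bibenzyls) is also known; what is new is running the aryl transfer inside a macrocycle so that it removes three atoms from the ring. The only ring closed in the bond-forming event is the transient five-membered spiro ring (5-exo-type ipso attack), and its collapse converts the 19-membered sulfonate ring into the 16-membered ring of the target because S, O and the oxygen-bearing carbon of ring D leave the ring perimeter. No stereocentre is formed. The step needs ipso attack to beat 1,6-addition to the free ortho CH of ring A (six-membered sultone) and direct reduction of the aryl radical: the reacting sites are fixed by the bromine and the sulfur, the ortho CH2CH2 bridge twists ring A and blocks one ortho site, and syringe-pump addition keeps the stannane concentration low. The bond formation is local, the tether joining the other ortho positions of rings A and D is the one already present in the only moderately strained product, and the closest bridge C–H (on the CH2 beta to ring D) could be reached only through a strained 1,4-hydrogen transfer.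

Step 14
Reactants: 19 dimethyl ether of the target
Product: 20 target
Conditions: BBr3 (excess), CH2Cl2, −78 °C to rt; then H2O
Reagents that add atoms: none
Why: Lewis acid demethylation of aryl methyl ethers with BBr3; the diaryl ether, the biaryl and the benzylic bridges are stable, and the free ring D phenol is only borylated and released again on hydrolysis.

**Compound list**
1 | 4-methoxy-2-methylbenzenesulfonyl chloride | COc1ccc(S(=O)(=O)Cl)c(C)c1 | starting material
2 | 4-methoxy-2-methylbenzenesulfonyl fluoride | COc1ccc(S(=O)(=O)F)c(C)c1 | intermediate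
3 | 2-(bromomethyl)-4-methoxybenzenesulfonyl fluoride | COc1ccc(S(=O)(=O)F)c(CBr)c1 | intermediate
4 | [2-(fluorosulfonyl)-5-methoxybenzyl]triphenylphosphonium bromide | COc1ccc(S(=O)(=O)F)c(C[P+](c2ccccc2)(c2ccccc2)c2ccccc2)c1.[Br-] | intermediate
5 | 3-benzyloxy-4-methoxybenzaldehyde | COc1ccc(C=O)cc1OCc1ccccc1 | starting material
6 | [2-(fluorosulfonyl)-5-methoxybenzylidene]triphenylphosphorane (not isolated) | COc1ccc(S(=O)(=O)F)c(C=P(c2ccccc2)(c2ccccc2)c2ccccc2)c1 | intermediate
7 | 4-methoxy-2-[2-(3-benzyloxy-4-methoxyphenyl)ethenyl]benzenesulfonyl fluoride (E/Z mixture) | COc1ccc(S(=O)(=O)F)c(C=Cc2ccc(OC)c(OCc3ccccc3)c2)c1 | intermediate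
8 | 2-[2-(3-hydroxy-4-methoxyphenyl)ethyl]-4-methoxybenzenesulfonyl fluoride | COc1ccc(S(=O)(=O)F)c(CCc2ccc(OC)c(O)c2)c1 | intermediate
9 | 2-bromo-3-hydroxybenzaldehyde | O=Cc1cccc(O)c1Br | starting material
10 | 2-bromo-3-(tert-butyldimethylsilyloxy)benzaldehyde | O=Cc1cccc(O[Si](C)(C)C(C)(C)C)c1Br | intermediate
11 | 4-(bromomethyl)phenylboronic acid pinacol ester | BrCc1ccc(B2OC(C)(C)C(C)(C)O2)cc1 | starting material
12 | [4-(4,4,5,5-tetramethyl-1,3,2-dioxaborolan-2-yl)benzyl]triphenylphosphonium bromide | [Br-].c1ccc(cc1)[P+](Cc1ccc(B2OC(C)(C)C(C)(C)O2)cc1)(c1ccccc1)c1ccccc1 | intermediate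
13 | [4-(4,4,5,5-tetramethyl-1,3,2-dioxaborolan-2-yl)benzylidene]triphenylphosphorane (not isolated) | CC1(C)OB(c2ccc(C=P(c3ccccc3)(c3ccccc3)c3ccccc3)cc2)OC1(C)C | intermediate
14 | tert-butyl[2-bromo-3-[2-[4-(4,4,5,5-tetramethyl-1,3,2-dioxaborolan-2-yl)phenyl]ethenyl]phenoxy]dimethylsilane (E/Z mixture) | CC(C)(C)[Si](C)(C)Oc1cccc(C=Cc2ccc(B3OC(C)(C)C(C)(C)O3)cc2)c1Br | intermediate
15 | tert-butyl[2-bromo-3-[2-[4-(4,4,5,5-tetramethyl-1,3,2-dioxaborolan-2-yl)phenyl]ethyl]phenoxy]dimethylsilane | CC(C)(C)[Si](C)(C)Oc1cccc(CCc2ccc(B3OC(C)(C)C(C)(C)O3)cc2)c1Br | intermediate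
16 | [4-[2-[2-bromo-3-(tert-butyldimethylsilyloxy)phenyl]ethyl]phenyl]boronic acid | CC(C)(C)[Si](C)(C)Oc1cccc(CCc2ccc(B(O)O)cc2)c1Br | intermediate
17 | 2-[2-[3-[4-[2-[2-bromo-3-(tert-butyldimethylsilyloxy)phenyl]ethyl]phenoxy]-4-methoxyphenyl]ethyl]-4-methoxybenzenesulfonyl fluoride | COc1ccc(S(=O)(=O)F)c(CCc2ccc(OC)c(Oc3ccc(CCc4cccc(O[Si](C)(C)C(C)(C)C)c4Br)cc3)c2)c1 | intermediate
18 | 19-membered macrocyclic aryl arenesulfonate (ring D–O–SO2–ring A; Br on ring D) | COc1ccc2c(c1)CCc1ccc(OC)c(c1)Oc1ccc(cc1)CCc1cccc(c1Br)OS2(=O)=O | intermediate
19 | dimethyl ether of the target (free ring D phenol) | COc1ccc2c(c1)CCc1ccc(OC)c(c1)Oc1ccc(cc1)CCc1cccc(O)c1-2 | intermediate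
20 | target | Oc1ccc2c(c1)CCc1ccc(O)c(c1)Oc1ccc(cc1)CCc1cccc(O)c1-2 | target

**Step count**
Total: 14 steps. Longest linear sequence: 9 steps (steps 1, 2, 3, 4, 5, 11, 12, 13, 14); the C–D branch (steps 6–10) joins at step 11.

**Steps most likely to fail**

Step 13 (labelled step). The aryl radical may be reduced before it transfers ring A, or may add to the free ortho CH of ring A and end as a sultone, so that the ring does not contract. Fallback by known biaryl macrocyclisation, setting out from 16 and returning at 19: commercial 2-bromo-5-methoxybenzyl bromide and PPh3 would give [(2-bromo-5-methoxyphenyl)methyl]triphenylphosphonium bromide F1. Excess K2CO3 with 18-crown-6 in CH2Cl2 would convert it into the ylide (2-bromo-5-methoxybenzylidene)triphenylphosphorane F2 in the flask, which with commercial 3-hydroxy-4-methoxybenzaldehyde would give 5-[2-(2-bromo-5-methoxyphenyl)ethenyl]-2-methoxyphenol F3. Diimide reduction (TsNHNH2, NaOAc) would give 5-[2-(2-bromo-5-methoxyphenyl)ethyl]-2-methoxyphenol F4. Chan–Lam coupling of F4 with 16 (Cu(OAc)2, pyridine, 4 Å MS, CH2Cl2, air) would give the open-chain dibromide silyl ether F5. An intramolecular Stille–Kelly coupling (Pd(PPh3)4 as the zerovalent palladium catalyst, Me3SnSnMe3, dioxane, reflux, high dilution), a reaction type already used to close the biaryl bond of macrocyclic bis(bibenzyls), would give the macrocyclic biaryl silyl ether F6. Bu4NF in THF would then free the ring D phenol to give 19.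

Step 12. Intermolecular exchange may outrun ring closure (oligomers), or the electron-rich, ortho-substituted sulfonyl fluoride may exchange too slowly. Fallback that makes the S–O bond between fragments and closes the 19-membered ring at the diaryl ether instead, setting out from 7 (with 15) and returning at 18: DBU-catalysed intermolecular sulfur–fluoride exchange of 7 with the silyl ether 15 would give the open-chain stilbene sulfonate F7. Diimide (TsNHNH2, NaOAc) would saturate it to the bibenzyl sulfonate benzyl ether F8. BCl3 with pentamethylbenzene at −78 °C would remove the benzyl group without touching the C–Br bond, giving the phenol pinacol boronate F9. NaIO4/NH4OAc would free the phenol boronic acid F10. A macrocyclising Chan–Lam coupling (Cu(OAc)2, pyridine, 4 Å MS, CH2Cl2, air, high dilution) would close the ether and give 18.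

Step 11. The free phenol of 8 may sulfonylate itself under the copper/pyridine conditions, or the coupling of the ortho-methoxy phenol may be slow enough for protodeboronation to win. Fallback that forms the ether before any sulfonyl fluoride is present, setting out from 16 and returning at 17: Chan–Lam coupling of 16 with commercial 3-hydroxy-4-methoxybenzaldehyde would give the diaryl ether aldehyde 3-[4-[2-[2-bromo-3-(tert-butyldimethylsilyloxy)phenyl]ethyl]phenoxy]-4-methoxybenzaldehyde F11. Wittig olefination with ylide 6, preformed from 4 with NaHMDS in THF at −78 °C, would give the open-chain stilbene sulfonyl fluoride F12. Anhydrous diimide reduction (2-nitrobenzenesulfonyl hydrazide, Et3N, CH2Cl2, rt), which spares the C–Br, S–F and Si–O bonds, would give 17.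

**Further compounds**
F1 | step 13 | [(2-bromo-5-methoxyphenyl)methyl]triphenylphosphonium bromide | COc1ccc(Br)c(C[P+](c2ccccc2)(c2ccccc2)c2ccccc2)c1.[Br-]
F2 | step 13 | (2-bromo-5-methoxybenzylidene)triphenylphosphorane (not isolated) | COc1ccc(Br)c(C=P(c2ccccc2)(c2ccccc2)c2ccccc2)c1
F3 | step 13 | 5-[2-(2-bromo-5-methoxyphenyl)ethenyl]-2-methoxyphenol (E/Z mixture) | COc1ccc(Br)c(C=Cc2ccc(OC)c(O)c2)c1
F4 | step 13 | 5-[2-(2-bromo-5-methoxyphenyl)ethyl]-2-methoxyphenol | COc1ccc(Br)c(CCc2ccc(OC)c(O)c2)c1
F5 | step 13 | open-chain dibromide silyl ether (Br on rings A and D) | COc1ccc(Br)c(CCc2ccc(OC)c(Oc3ccc(CCc4cccc(O[Si](C)(C)C(C)(C)C)c4Br)cc3)c2)c1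
F6 | step 13 | tert-butyldimethylsilyl ether of 19 at the ring D oxygen | COc1ccc2c(c1)CCc1ccc(OC)c(c1)Oc1ccc(cc1)CCc1cccc(O[Si](C)(C)C(C)(C)C)c1-2
F7 | step 12 | open-chain stilbene sulfonate (benzyl ether, pinacol boronate, Br; E/Z mixture) | COc1ccc(S(=O)(=O)Oc2cccc(CCc3ccc(B4OC(C)(C)C(C)(C)O4)cc3)c2Br)c(C=Cc2ccc(OC)c(OCc3ccccc3)c2)c1
F8 | step 12 | open-chain bibenzyl sulfonate (benzyl ether, pinacol boronate, Br) | COc1ccc(S(=O)(=O)Oc2cccc(CCc3ccc(B4OC(C)(C)C(C)(C)O4)cc3)c2Br)c(CCc2ccc(OC)c(OCc3ccccc3)c2)c1
F9 | step 12 | open-chain sulfonate with free ring B phenol and pinacol boronate | COc1ccc(S(=O)(=O)Oc2cccc(CCc3ccc(B4OC(C)(C)C(C)(C)O4)cc3)c2Br)c(CCc2ccc(OC)c(O)c2)c1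
F10 | step 12 | open-chain sulfonate with free ring B phenol and boronic acid | COc1ccc(S(=O)(=O)Oc2cccc(CCc3ccc(B(O)O)cc3)c2Br)c(CCc2ccc(OC)c(O)c2)c1
F11 | step 11 | 3-[4-[2-[2-bromo-3-(tert-butyldimethylsilyloxy)phenyl]ethyl]phenoxy]-4-methoxybenzaldehyde | COc1ccc(C=O)cc1Oc1ccc(CCc2cccc(O[Si](C)(C)C(C)(C)C)c2Br)cc1
F12 | step 11 | open-chain stilbene sulfonyl fluoride (E/Z mixture) | COc1ccc(S(=O)(=O)F)c(C=Cc2ccc(OC)c(Oc3ccc(CCc4cccc(O[Si](C)(C)C(C)(C)C)c4Br)cc3)c2)c1
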